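Early in the south run, L falls to 46.6% by 0.208 d while G reaches 21.6%. Your next decision is how to charge L.

| flask | L | X | temperature | remark | time |
|---|---|---|---|---|---|
| south | 44 mM | 1.8 equiv | 50 °C | run made earlier |  |
| north-west | 88 mM | 1.8 equiv | 50 °C | run made earlier |  |
| Thursday's | 44 mM (fed, over 2.5 d) | 1.80 equiv | 50 °C | all else is in the flask from the start; the feed brings no volume worth counting | 4.0 d |
| Wednesday's | 44 mM | 1.80 equiv | 50 °C | everything together at the start | 4.0 d |
| Tuesday's | 44 mM (fed, over 2.5 d) | 1.80 equiv |  | the addition at 20 °C, then warmed to 50 °C; the feed brings no volume worth counting | 4.0 d |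
| Monday's | 44 mM (in portions, 3, over 2.5 d) | 1.80 equiv | 50 °C | first portion at the start, last at 2.5 d | 4.0 d |

south run (percent of the L charged)

| time / d | G / % | L / % |
|---|---|---|
| 0.208 | 21.6 | 46.6 |
| 0.333 | 27.9 | 33.4 |
| 0.500 | 34.9 | 22.8 |
| 0.833 | 43.8 | 12.4 |
| 1.67 | 50.4 | 3.1 |
| 2.50 | 52.6 | 0.7 |

north-west run (percent of the L charged)

| time / h | G / % | L / % |
|---|---|---|
| 0.833 | 4.7 | 77.0 |
| 1.33 | 6.9 | 68.0 |
| 2.00 | 9.5 | 57.9 |
| 4.00 | 16.0 | 39.5 |
| 6.00 | 19.5 | 29.0 |
| 10.0 | 25.8 | 17.5 |

(readings scatter by 0.5 percentage points)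

- the earlier runs do not show what temperature does; that part of a forecast is a guess

1. the flask with the highest amount of G, in percent of the L charged ("all alike" if they lie within 1.5 percentage points) (Thursday's / Wednesday's / Tuesday's / Monday's / all alike)
2. final G, as a percentage of the L charged, in Thursday's
3. final G, as a percentage of the L charged, in Wednesday's
4. final G, as a percentage of the L charged, in Tuesday's
5. final G, as a percentage of the L charged, in Monday's

1. Work with l, the fraction of L left: [L] over the charge. Let the selectivity, the share of spent L that becomes G, be one over (one plus a·l).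

2. The south run from the start to 0.208 d gives a = 2.01. The next window, to 0.500 d, gives 2.28. Take the mean, 2.14. This is the crowding number: L lost per L turned into G at l of one, with 44 mM charged. The north-west run, with 88 mM, gives 3.99 up to 4.00 h, twice the first south figure. So a rose with the charge in these two runs.

3. G gained as l falls is the ln of the ratio of (one plus a·l) at the two ends, over a. With l going from one to near zero, you reckon 53.5% for Wednesday's.

4. The south reading at 0.833 d gives a first-order constant of 1.41 d⁻¹. For Thursday's feed over 2.5 d, you reckon l near 19.8%, where the share is 70.2%. With the tail, you reckon 72.8% for Thursday's, more than Wednesday's. So you feed, and at 50 °C, where the runs were made. What the cold does is a guess.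

5. The forecast names Thursday's: 73% there, 53% for Wednesday's, 70% for Monday's and 53% for Tuesday's, since “L mostly accumulates at 20 °C, so it behaves like batch”.

6. The flasks give Thursday's the most: 71.5%, against 52.8% for Wednesday's, 47.1% for Tuesday's and 68.6% for Monday's.

    2 L → D (k = 0.0259 M⁻¹ min⁻¹, Ea = 75.0 kJ mol⁻¹)
    X ⇌ Q (K = 0.300, k = 0.00246 min⁻¹, Ea = 99.0 kJ mol⁻¹, ΔH = −30.0 kJ mol⁻¹)
    L ⇌ J + Z (K = 5.11 × 10⁻⁴ M, k = 0.00110 min⁻¹, Ea = 108 kJ mol⁻¹, ΔH = −74.0 kJ mol⁻¹)
    X + J → G (k = 6.19 M⁻¹ min⁻¹, Ea = 42.0 kJ mol⁻¹)
    (constants at 50 °C)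

Tuesday's held 84.4% L and 2.93% G at the change of temperature, and a = 2.14 carried from there down to 3.74% L gives 47.5% G, against 47.1%. Monday's, from 3.68% L plus its last portion down to 3.02% L, gives 69.5% G, against 68.6%. In Tuesday's at 2.74 d, counting forward rates, L went to J and Z faster than to D, by a factor of 1.3.

The earlier runs and the new flask are calculated on assumed constants; noise was put on by code.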